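**Retrosynthetic overview**
- The strategy rests on the homoallylic alcohol unit C6(O)–C7–C11(=C13H2) of the ten-membered carbocycle, in which C6 is also the ε-carbon of the furanone dienone C1(=O)–C2=C3–C4=C5. That unit is what a [2,3]-Wittig shift of a C6–O–C13 allylic ether leaves behind, and the conjugation makes C6–H the only acidic C–H of such an ether.
- Key disconnection: C6–C7, by contraction of the thirteen-membered furanone-bridged bis-allylic ether (C8 trans to C13 on C7=C11). The endgame is O6 acylation, desilylation, oxidative closure of the O8–C12 methylene lactone and release of the side-chain hydroxyl.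
- The macrocyclic ether is closed at C1–C2 by chromium-mediated alkynylation of a C1 aldehyde, then oxidised and cyclised to the furanone (O10 to C3). The C6–O–C13 ether is made first and intermolecularly, because a C6 alkoxide beside a finished furanone would add to C3, and every hydride step is placed before the furanone exists.
- C8 (S) comes from Noyori reduction of a C8 ynone; the C7=C11 geometry and C12 from trans-hydroalumination/iodination and Stille hydroxymethylation; C1, C8–C10 and C14 from (R)-citramalic acid; C2–C6 and C15 from (Z)-3-methylpent-2-en-4-yn-1-ol; C7, C11 and C13 from propargyl bromide.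
- Ring order: thirteen-membered ring, furanone, ten-membered carbocycle, methylene lactone.

Key step: step 18

Remarks on the chemistry:
- Germacrane numbering is used for all compounds: C1 ketone, C2=C3, C4(C15)=C5, C6 to C9, C10 (C14 and ring oxygen), C11, C12 (lactone carbonyl), C13 (exocyclic methylene).
- TBS = tert-butyldimethylsilyl, TMS = trimethylsilyl, PMB = 4-methoxybenzyl.
- (Z)-3-Methylpent-2-en-4-yn-1-ol is assumed to be bought as the pure Z isomer.
- The (S,S)-TsDPEN ruthenium catalyst is assumed to give the S carbinol, as it does with other alkynyl ketones.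

**Route**

Step 1
Reactants: 1 (R)-citramalic acid
Product: 2 dimethyl (2R)-2-hydroxy-2-methylbutanedioate
Conditions: MeOH, HCl (cat.), 40 °C
Reagents that add atoms: methanol, CO
Why: Fischer esterification of both carboxyl groups, which leaves the tertiary carbinol and the R configuration at C10 untouched.

Step 2
Reactants: 2 dimethyl (2R)-2-hydroxy-2-methylbutanedioate
Product: 3 methyl (3R)-3,4-dihydroxy-3-methylbutanoate
Conditions: BH3·SMe2 (1.05 equiv), NaBH4 (5 mol%), THF, 0 °C to rt; MeOH quench
Reagents that add atoms: none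
Why: Hydroxyl-directed borane reduction, in which the tertiary alkoxyborane delivers hydride through a five-membered chelate to the adjacent C1 ester only, as in the selective reduction of malate diesters, so the C8 ester should survive.

Step 3
Reactants: 3 methyl (3R)-3,4-dihydroxy-3-methylbutanoate
Product: 4 methyl 2-[(4R)-2,2,4-trimethyl-1,3-dioxolan-4-yl]acetate
Conditions: Me2C(OMe)2, TsOH·H2O (cat.), acetone, rt
Reagents that add atoms: 2,2-dimethoxypropane, COC(C)(C)OC
Why: Acid-catalysed transketalisation to the five-membered acetonide, which masks C1 and O10 during the organometallic and hydride steps.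

Step 4
Reactants: 4 methyl 2-[(4R)-2,2,4-trimethyl-1,3-dioxolan-4-yl]acetate
Product: 5 N-methoxy-N-methyl-2-[(4R)-2,2,4-trimethyl-1,3-dioxolan-4-yl]acetamide
Conditions: MeNH(OMe)·HCl, i-PrMgCl, THF, −20 to 0 °C
Reagents that add atoms: N,O-dimethylhydroxylamine hydrochloride, CNOC.Cl
Why: Weinreb amide formation by aminolysis of the methyl ester with the chloromagnesium amide made in the flask.

Step 5
Reactants: 6 (2Z)-3-methylpent-2-en-4-yn-1-ol
Product: 9 (2Z)-3-methyl-5-(trimethylsilyl)pent-2-en-4-yn-1-ol, via dilithium alkoxide acetylide 7 (not isolated), via C,O-bis(trimethylsilyl) compound 8 (not isolated)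
Conditions: n-BuLi (2.1 equiv), THF, −78 to 0 °C; TMSCl (2.2 equiv), −78 °C to rt; 1 M HCl, rt
Reagents that add atoms: chlorotrimethylsilane, C[Si](C)(C)Cl
Why: C,O-bis-silylation of the dianion followed by selective hydrolysis of the labile O–Si bond leaves the alkynylsilane, which blocks C2 while the acetylide chemistry is done at C7.

Step 6
Reactants: 9 (2Z)-3-methyl-5-(trimethylsilyl)pent-2-en-4-yn-1-ol; 10 propargyl bromide
Product: 12 trimethyl[(3Z)-3-methyl-5-(prop-2-yn-1-yloxy)pent-3-en-1-yn-1-yl]silane, via sodium alkoxide 11 (not isolated)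
Conditions: NaH, THF, 0 °C; propargyl bromide, Bu4NI (cat.), 0 °C to rt
Reagents that add atoms: none
Why: Williamson etherification (SN2 on propargyl bromide) installs the C6–O–C13 ether at the outset, when O6 is a simple allylic alkoxide and no furanone is present that it could attack at C3.

Step 7
Reactants: 12 trimethyl[(3Z)-3-methyl-5-(prop-2-yn-1-yloxy)pent-3-en-1-yn-1-yl]silane; 5 N-methoxy-N-methyl-2-[(4R)-2,2,4-trimethyl-1,3-dioxolan-4-yl]acetamide
Product: 14 5-{[(2Z)-3-methyl-5-(trimethylsilyl)pent-2-en-4-yn-1-yl]oxy}-1-[(4R)-2,2,4-trimethyl-1,3-dioxolan-4-yl]pent-3-yn-2-one, via lithium acetylide 13 (not isolated)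
Conditions: 12 (1.3 equiv), n-BuLi (1.25 equiv), THF, −78 °C; then 5, −78 to −20 °C; aq. NH4Cl
Reagents that add atoms: none
Why: Acylation of a lithium acetylide by a Weinreb amide stops at the ketone because the chelated tetrahedral intermediate lasts until work-up, and only the terminal C7–H is acidic enough for n-BuLi at −78 °C.

Step 8
Reactants: 14 the C8 ynone
Product: 15 (2S)-5-{[(2Z)-3-methyl-5-(trimethylsilyl)pent-2-en-4-yn-1-yl]oxy}-1-[(4R)-2,2,4-trimethyl-1,3-dioxolan-4-yl]pent-3-yn-2-ol
Conditions: Ru[(S,S)-TsDPEN](p-cymene) (2 mol%), i-PrOH, rt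
Reagents that add atoms: none
Why: Noyori asymmetric transfer hydrogenation of an alkynyl ketone, in which the alkyne takes the place of the aryl group of the usual model, so the (S,S) catalyst should set the 8S carbinol under reagent control.

Step 9
Reactants: 15 the (8S)-propargylic alcohol
Product: 17 (2S,3Z)-4-iodo-5-{[(2Z)-3-methyl-5-(trimethylsilyl)pent-2-en-4-yn-1-yl]oxy}-1-[(4R)-2,2,4-trimethyl-1,3-dioxolan-4-yl]pent-3-en-2-ol, via cyclic sodium alkenylalanate 16 (not isolated)
Conditions: NaAlH2(OCH2CH2OMe)2 (1.6 equiv), THF, 0 °C; then I2, THF, −78 to 0 °C; aq. Na2S2O3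
Reagents that add atoms: iodine, II
Why: Hydroxyl-directed trans-hydroalumination places hydrogen on C7 and aluminium on C11, and iodinolysis with retention gives the alkenyl iodide with iodine cis to C8, which fixes the C7=C11 geometry (C13 trans to C8).

Step 10
Reactants: 17 the (Z)-alkenyl iodide; 18 (tributylstannyl)methanol
Product: 19 (2E,4S)-2-({[(2Z)-3-methyl-5-(trimethylsilyl)pent-2-en-4-yn-1-yl]oxy}methyl)-5-[(4R)-2,2,4-trimethyl-1,3-dioxolan-4-yl]pent-2-ene-1,4-diol
Conditions: Pd(PPh3)4 (10 mol%), 1,4-dioxane, 90 °C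
Reagents that add atoms: none
Why: Stille cross-coupling of the alkenyl iodide with the hydroxymethylstannane proceeds with retention of alkene geometry and so places C12 cis to C8.

Step 11
Reactants: 19 the C8,C12 diol
Product: 20 bis-TBS ether of 19 (O8 and O12 silylated)
Conditions: TBSCl, imidazole, DMF, rt
Reagents that add atoms: tert-butyldimethylsilyl chloride, CC(C)(C)[Si](C)(C)Cl
Why: Standard silylation of the primary and the secondary hydroxyl group.

Step 12
Reactants: 20 the bis-TBS ether
Product: 21 1-iodoalkyne (iodine on C2 in place of SiMe3)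
Conditions: NIS, AgNO3 (10 mol%), acetone, rt, dark
Reagents that add atoms: N-iodosuccinimide, O=C1CCC(=O)N1I
Why: Silver-catalysed iododesilylation converts the alkynylsilane directly into the 1-iodoalkyne needed for chromium insertion, under neutral conditions that spare silyl ethers and alkenes.

Step 13
Reactants: 21 the 1-iodoalkyne
Product: 22 1,2-diol (C1 primary and C10 tertiary hydroxyl free)
Conditions: CeCl3·7H2O, oxalic acid (cat.), MeCN, rt
Reagents that add atoms: none
Why: Mild Lewis-acid-assisted hydrolysis should cleave the acetonide of the tertiary 1,2-diol faster than the two TBS ethers.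

Step 14
Reactants: 22 the 1,2-diol
Product: 23 α-hydroxy aldehyde (C1 aldehyde, C10 tertiary hydroxyl)
Conditions: SO3·pyridine, DMSO, i-Pr2NEt, CH2Cl2, 0 °C
Reagents that add atoms: none
Why: Parikh–Doering oxidation of the primary alcohol, since activated DMSO does not cleave 1,2-diols and the tertiary hydroxyl cannot be oxidised.

Step 15
Reactants: 23 the α-hydroxy aldehyde
Product: 25 thirteen-membered cyclic ether ynediol (C1 epimers), via alkynyl-CrCl2 species 24 (not isolated)
Conditions: CrCl2 (8 equiv), NiCl2 (2 mol%), THF, rt, slow addition (final 2 mM)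
Reagents that add atoms: none
Why: Intramolecular Nozaki–Hiyama–Kishi alkynylation, in which chromium inserts into the C–I bond and the alkynylchromium adds to the non-enolisable aldehyde under high dilution to close the ring at C1–C2; the new C1 carbinol is oxidised next, so its configuration does not matter.

Step 16
Reactants: 25 the macrocyclic ynediol
Product: 26 thirteen-membered α'-hydroxy ynone
Conditions: IBX, DMSO, rt
Reagents that add atoms: none
Why: IBX oxidation of the secondary propargylic alcohol, a reagent that oxidises 1,2-diols to ketols without C–C cleavage and leaves the tertiary alcohol.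

Step 17
Reactants: 26 the macrocyclic α'-hydroxy ynone
Product: 28 thirteen-membered furanone-bridged bis-allylic ether (4Z; C8 trans to C13 on C7=C11; 8S,10R; O8 and O12 as TBS ethers), via β-diethylamino enone 27 (not isolated)
Conditions: Et2NH, EtOH, rt; then AcOH, H2O, rt
Reagents that add atoms: none
Why: Conjugate addition of diethylamine to the ynone and, on acidification, addition of the C10 hydroxyl to C3 with loss of the amine (addition–elimination), the classical 3(2H)-furanone synthesis from α'-hydroxy ynones, which avoids π-acid catalysts that could engage the neighbouring allyl ether.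

Step 18
Reactants: 28 the thirteen-membered furanone-bridged bis-allylic ether
Product: 31 ten-membered C6 carbinol (6R,7S,8S,10R; 4Z) with the 3-(TBS-oxy)prop-1-en-2-yl group on C7, via lithium trienolate 29 (not isolated), via lithium alkoxide 30 (not isolated)
Conditions: LiN(i-Pr)2 (1.3 equiv), THF, −78 °C, then −78 to −20 °C; AcOH, −78 °C
Reagents that add atoms: none
Why: Proposed new method: LiN(i-Pr)2 should remove a C6 proton, the only C–H whose anion is conjugated through C5=C4 and C3=C2 to the C1 ketone (the C13 protons are merely allylic and C15 is cross-conjugated), to give trienolate 29, the same distal deprotonation by which 5-alkyl-3(2H)-furanones are metalated on the side chain. C6 then bonds to C7 through a five-membered envelope (C6, O, C13, C11, C7) while O–C13 breaks, a six-electron [2,3]-sigmatropic (Wittig) shift; the closest known reactions are the alkyllithium-induced [2,3]-Wittig contractions of thirteen-membered bis-allylic and allylic propargylic ethers to ten-membered carbocycles and the [2,3]-Wittig shifts of α-allyloxy ketone and ester enolates, but a carbanion at the ε-terminus of a furanone trienolate has not been used in this way. The ten-membered carbocycle C1–C10 is closed by this transannular C–C bond formation, a 13 to 10 ring contraction that also turns C7=C11 into the exocyclic C11=C13 methylene and leaves alkoxide 30. C6 and C7 arise together: with C8 trans to C13 on the alkene and C5 in the less hindered exo position of the envelope the 6,7-relation of the target results, and the face of C7 is set by C8, whose hydrogen eclipses the alkene toward C12 (allylic 1,3-strain) so that C6, tethered through C9, arrives anti to the C8 silyloxy group. The step needs metalation at C6 and not C13 (secured by the conjugation), bond formation from C6 and not from C2 or C4 of the trienolate (only C6 carries the oxygen of the allowed five-membered array), retention of the 4Z geometry (an E alkene beside the oxygen bridge would be too strained in the ten-membered ring) and a cold acidic quench before alkoxide 30 can take silicon from O8 or add to C3.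

Step 19
Reactants: 32 methyl acrylate; 33 4-methoxybenzyl alcohol
Product: 34 methyl 3-[(4-methoxybenzyl)oxy]propanoate
Conditions: KOt-Bu (5 mol%), THF, 0 °C
Reagents that add atoms: none
Why: Base-catalysed oxa-Michael addition of the benzylic alcohol to the acrylate.

Step 20
Reactants: 34 methyl 3-[(4-methoxybenzyl)oxy]propanoate; 35 acetaldehyde
Product: 37 methyl 3-hydroxy-2-{[(4-methoxybenzyl)oxy]methyl}butanoate (diastereomer mixture), via lithium ester enolate 36 (not isolated)
Conditions: LiN(i-Pr)2, THF, −78 °C; then MeCHO, −78 °C; aq. NH4Cl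
Reagents that add atoms: none
Why: Aldol addition of the lithium ester enolate at −78 °C, cold enough to suppress β-elimination of the alkoxide; both new stereocentres are removed in the next step.

Step 21
Reactants: 37 the aldol
Product: 39 methyl (2E)-2-{[(4-methoxybenzyl)oxy]methyl}but-2-enoate, via mesylate 38 (not isolated)
Conditions: MsCl, Et3N, CH2Cl2, 0 °C; then DBU, rt
Reagents that add atoms: none
Why: Mesylation and E1cB elimination, which should favour the more stable E enoate (methyl trans to the ester), the geometry of the target side chain; any Z isomer would be removed by chromatography.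

Step 22
Reactants: 39 the E enoate
Product: 41 (2E)-2-{[(4-methoxybenzyl)oxy]methyl}but-2-enoic acid, via lithium carboxylate 40 (not isolated)
Conditions: LiOH, THF/H2O, rt; then 1 M HCl
Reagents that add atoms: lithium hydroxide, [Li+].[OH-]
Why: Saponification of the methyl ester followed by acidification.

Step 23
Reactants: 31 the ten-membered C6 carbinol; 41 the PMB-protected side-chain acid
Product: 43 O6 ester of 31 (6R,7S,8S,10R), via mixed anhydride 42 (not isolated)
Conditions: 41, 2,4,6-Cl3C6H2COCl, Et3N, THF, rt; then 31, DMAP, toluene, rt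
Reagents that add atoms: none
Why: Yamaguchi esterification through the mixed anhydride acylates the hindered C6 hydroxyl, the only free hydroxyl group, and touches no stereocentre.

Step 24
Reactants: 43 the bis-TBS ester
Product: 44 C8,C12 diol (6R,7R,8S,10R)
Conditions: HF·pyridine, pyridine, THF, 0 °C to rt
Reagents that add atoms: none
Why: Fluoride cleavage of both TBS ethers under buffered, slightly acidic conditions, which should spare the PMB ether and the esters and avoid base-induced acyl migration from O6 to O8.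

Step 25
Reactants: 44 the C8,C12 diol
Product: 47 PMB-protected target (α-methylene-γ-butyrolactone closed between C12 and O8), via hydroxy enal 45 (not isolated), via lactol 46 (not isolated)
Conditions: TEMPO (20 mol%), PhI(OAc)2 (2.5 equiv), CH2Cl2, rt
Reagents that add atoms: none
Why: TEMPO-catalysed oxidative lactonisation, in which the primary allylic alcohol is oxidised to the enal, the C8 hydroxyl closes the lactol and the lactol is oxidised further, while the secondary C8 hydroxyl is not oxidised at a competitive rate.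

Step 26
Reactants: 47 the PMB-protected target
Product: 48 CNP0323575.1
Conditions: DDQ, CH2Cl2/pH 7 buffer, 0 °C
Reagents that add atoms: none
Why: Oxidative cleavage of the PMB ether with DDQ under buffered conditions should release the side-chain hydroxyl without affecting the methylene lactone, the furanone or the esters.

**Compound list**
1 | (R)-citramalic acid, (2R)-2-hydroxy-2-methylbutanedioic acid | C[C@@](CC(=O)O)(C(=O)O)O | starting material
2 | dimethyl (2R)-2-hydroxy-2-methylbutanedioate | C[C@@](CC(=O)OC)(C(=O)OC)O | intermediate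
3 | methyl (3R)-3,4-dihydroxy-3-methylbutanoate | C[C@@](CC(=O)OC)(CO)O | intermediate
4 | methyl 2-[(4R)-2,2,4-trimethyl-1,3-dioxolan-4-yl]acetate | C[C@@]1(CC(=O)OC)COC(C)(C)O1 | intermediate
5 | N-methoxy-N-methyl-2-[(4R)-2,2,4-trimethyl-1,3-dioxolan-4-yl]acetamide | C[C@@]1(CC(=O)N(C)OC)COC(C)(C)O1 | intermediate
6 | (2Z)-3-methylpent-2-en-4-yn-1-ol | C#C/C(C)=C\CO | starting material
7 | dilithium alkoxide acetylide of 6 | [Li+].[Li+].[C-]#C/C(C)=C\C[O-] | intermediate
8 | trimethyl{[(2Z)-3-methyl-5-(trimethylsilyl)pent-2-en-4-yn-1-yl]oxy}silane | C[Si](C)(C)C#C/C(C)=C\CO[Si](C)(C)C | intermediate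
9 | (2Z)-3-methyl-5-(trimethylsilyl)pent-2-en-4-yn-1-ol | C[Si](C)(C)C#C/C(C)=C\CO | intermediate
10 | propargyl bromide (3-bromoprop-1-yne) | C#CCBr | starting material
11 | sodium alkoxide of 9 | [Na+].[O-]C/C=C(C)\C#C[Si](C)(C)C | intermediate
12 | trimethyl[(3Z)-3-methyl-5-(prop-2-yn-1-yloxy)pent-3-en-1-yn-1-yl]silane | C[Si](C)(C)C#C/C(C)=C\COCC#C | intermediate
13 | lithium acetylide of 12 (lithiated at the propargyl ether terminus, C7) | [Li+].[C-]#CCOC/C=C(C)\C#C[Si](C)(C)C | intermediate
14 | 5-{[(2Z)-3-methyl-5-(trimethylsilyl)pent-2-en-4-yn-1-yl]oxy}-1-[(4R)-2,2,4-trimethyl-1,3-dioxolan-4-yl]pent-3-yn-2-one | C[Si](C)(C)C#C/C(C)=C\COCC#CC(=O)C[C@]1(C)COC(C)(C)O1 | intermediate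
15 | (2S)-5-{[(2Z)-3-methyl-5-(trimethylsilyl)pent-2-en-4-yn-1-yl]oxy}-1-[(4R)-2,2,4-trimethyl-1,3-dioxolan-4-yl]pent-3-yn-2-ol | C[Si](C)(C)C#C/C(C)=C\COCC#C[C@@H](O)C[C@]1(C)COC(C)(C)O1 | intermediate
16 | cyclic sodium alkenylalanate from 15 (aluminium bound to C11 and O8, two 2-methoxyethoxy ligands) | C[Si](C)(C)C#C/C(C)=C\COCC1=C[C@H](C[C@]2(C)COC(C)(C)O2)O[Al-]1(OCCOC)OCCOC.[Na+] | intermediate
17 | (2S,3Z)-4-iodo-5-{[(2Z)-3-methyl-5-(trimethylsilyl)pent-2-en-4-yn-1-yl]oxy}-1-[(4R)-2,2,4-trimethyl-1,3-dioxolan-4-yl]pent-3-en-2-ol | C[Si](C)(C)C#C/C(C)=C\COC/C(I)=C/[C@@H](O)C[C@]1(C)COC(C)(C)O1 | intermediate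
18 | (tributylstannyl)methanol | CCCC[Sn](CCCC)(CCCC)CO | starting material
19 | (2E,4S)-2-({[(2Z)-3-methyl-5-(trimethylsilyl)pent-2-en-4-yn-1-yl]oxy}methyl)-5-[(4R)-2,2,4-trimethyl-1,3-dioxolan-4-yl]pent-2-ene-1,4-diol (C12 hydroxymethyl cis to C8) | C[Si](C)(C)C#C/C(C)=C\COC/C(CO)=C/[C@@H](O)C[C@]1(C)COC(C)(C)O1 | intermediate
20 | bis-TBS ether of 19 (O8 and O12 silylated) | C[Si](C)(C)C#C/C(C)=C\COC/C(CO[Si](C)(C)C(C)(C)C)=C/[C@@H](O[Si](C)(C)C(C)(C)C)C[C@]1(C)COC(C)(C)O1 | intermediate
21 | 1-iodoalkyne from 20 (iodine on C2) | IC#C/C(C)=C\COC/C(CO[Si](C)(C)C(C)(C)C)=C/[C@@H](O[Si](C)(C)C(C)(C)C)C[C@]1(C)COC(C)(C)O1 | intermediate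
22 | 1,2-diol from 21 (C1 primary and C10 tertiary hydroxyl; 8S,10R) | IC#C/C(C)=C\COC/C(CO[Si](C)(C)C(C)(C)C)=C/[C@@H](O[Si](C)(C)C(C)(C)C)C[C@@](C)(O)CO | intermediate
23 | α-hydroxy aldehyde from 22 (C1 aldehyde; 8S,10R) | IC#C/C(C)=C\COC/C(CO[Si](C)(C)C(C)(C)C)=C/[C@@H](O[Si](C)(C)C(C)(C)C)C[C@@](C)(O)C=O | intermediate
24 | alkynyl-CrCl2 species from 23 | Cl[Cr](Cl)C#C/C(C)=C\COC/C(CO[Si](C)(C)C(C)(C)C)=C/[C@@H](O[Si](C)(C)C(C)(C)C)C[C@@](C)(O)C=O | intermediate
25 | thirteen-membered cyclic ether ynediol (C1 and C10 hydroxyl, C2≡C3, 4Z, C6–O–C13, 8S,10R, C1 epimers) | CC(C)(C)[Si](C)(C)OC/C1=C\[C@@H](O[Si](C)(C)C(C)(C)C)C[C@@](C)(O)C(O)C#C/C(C)=C\COC1 | intermediate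
26 | thirteen-membered α'-hydroxy ynone (C1 ketone, C10 hydroxyl) | CC(C)(C)[Si](C)(C)OC/C1=C\[C@@H](O[Si](C)(C)C(C)(C)C)C[C@@](C)(O)C(=O)C#C/C(C)=C\COC1 | intermediate
27 | β-diethylamino enone from 26 (amine on C3, C2=C3 geometry undefined) | CC(C)(C)[Si](C)(C)OC/C1=C\[C@@H](O[Si](C)(C)C(C)(C)C)C[C@@](C)(O)C(=O)C=C(N(CC)CC)/C(C)=C\COC1 | intermediate
28 | thirteen-membered furanone-bridged bis-allylic ether, key-step precursor (4Z, 8S,10R, bis-TBS) | CC(C)(C)[Si](C)(C)OC/C1=C\[C@@H](O[Si](C)(C)C(C)(C)C)C[C@@]2(C)OC(=CC2=O)/C(C)=C\COC1 | intermediate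
29 | lithium trienolate of 28 (delocalised over O1, C2, C4, C6) | CC(C)(C)[Si](C)(C)OC/C1=C\[C@@H](O[Si](C)(C)C(C)(C)C)C[C@@]2(C)OC(C=C2[O-])=C(C)C=COC1.[Li+] | intermediate
30 | lithium C6 alkoxide of 31 | C=C(CO[Si](C)(C)C(C)(C)C)[C@@H]1[C@@H](O[Si](C)(C)C(C)(C)C)C[C@@]2(C)OC(=CC2=O)/C(C)=C\[C@H]1[O-].[Li+] | intermediate
31 | ten-membered C6 carbinol, key-step product (6R,7S,8S,10R; 4Z; bis-TBS) | C=C(CO[Si](C)(C)C(C)(C)C)[C@@H]1[C@@H](O[Si](C)(C)C(C)(C)C)C[C@@]2(C)OC(=CC2=O)/C(C)=C\[C@H]1O | intermediate
32 | methyl acrylate | C=CC(=O)OC | starting material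
33 | 4-methoxybenzyl alcohol | COc1ccc(CO)cc1 | starting material
34 | methyl 3-[(4-methoxybenzyl)oxy]propanoate | COC(=O)CCOCc1ccc(OC)cc1 | intermediate
35 | acetaldehyde | CC=O | starting material
36 | lithium enolate of 34 | [Li+].[O-]C(OC)=CCOCc1ccc(OC)cc1 | intermediate
37 | methyl 3-hydroxy-2-{[(4-methoxybenzyl)oxy]methyl}butanoate (diastereomer mixture) | COC(=O)C(COCc1ccc(OC)cc1)C(C)O | intermediate
38 | mesylate of 37 | COC(=O)C(COCc1ccc(OC)cc1)C(C)OS(C)(=O)=O | intermediate
39 | methyl (2E)-2-{[(4-methoxybenzyl)oxy]methyl}but-2-enoate | COC(=O)/C(=C/C)COCc1ccc(OC)cc1 | intermediate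
40 | lithium (2E)-2-{[(4-methoxybenzyl)oxy]methyl}but-2-enoate | [Li+].[O-]C(=O)/C(=C/C)COCc1ccc(OC)cc1 | intermediate
41 | (2E)-2-{[(4-methoxybenzyl)oxy]methyl}but-2-enoic acid | OC(=O)/C(=C/C)COCc1ccc(OC)cc1 | intermediate
42 | mixed anhydride of 41 and 2,4,6-trichlorobenzoic acid | O=C(OC(=O)/C(=C/C)COCc1ccc(OC)cc1)c1c(Cl)cc(Cl)cc1Cl | intermediate
43 | O6 ester of 31 with acid 41 (6R,7S,8S,10R; bis-TBS) | C=C(CO[Si](C)(C)C(C)(C)C)[C@@H]1[C@@H](O[Si](C)(C)C(C)(C)C)C[C@@]2(C)OC(=CC2=O)/C(C)=C\[C@H]1OC(=O)/C(=C/C)COCc1ccc(OC)cc1 | intermediate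
44 | C8,C12 diol of 43 (6R,7R,8S,10R) | C=C(CO)[C@@H]1[C@@H](O)C[C@@]2(C)OC(=CC2=O)/C(C)=C\[C@H]1OC(=O)/C(=C/C)COCc1ccc(OC)cc1 | intermediate
45 | hydroxy enal from 44 (C12 aldehyde, C8 hydroxyl) | C=C(C=O)[C@@H]1[C@@H](O)C[C@@]2(C)OC(=CC2=O)/C(C)=C\[C@H]1OC(=O)/C(=C/C)COCc1ccc(OC)cc1 | intermediate
46 | lactol from 45 (O8–C12 hemiacetal, C12 epimers) | C=C1C(O)O[C@H]2C[C@@]3(C)OC(=CC3=O)/C(C)=C\[C@@H](OC(=O)/C(=C/C)COCc4ccc(OC)cc4)[C@H]12 | intermediate
47 | PMB ether of the target (6R,7R,8S,10R) | C=C1C(=O)O[C@H]2C[C@@]3(C)OC(=CC3=O)/C(C)=C\[C@@H](OC(=O)/C(=C/C)COCc4ccc(OC)cc4)[C@H]12 | intermediate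
48 | CNP0323575.1 (6R,7R,8S,10R; 4Z; side chain 2E) | C=C1C(=O)O[C@H]2C[C@@]3(C)OC(=CC3=O)/C(C)=C\[C@@H](OC(=O)/C(=C/C)CO)[C@H]12 | target

**Step count and risks**

Total step count: 26. Longest linear sequence: 20 steps (steps 1–4, 7–18 and 23–26, from (R)-citramalic acid).

Steps most likely to fail:

1. Step 18 (proposed new method). The delocalised lithium trienolate may be too weak a nucleophile at C6, so that no shift occurs at temperatures where the anion is stable. On warming, a radical [1,2]-shift or silyl transfer from O8 to the new C6 alkoxide could take over, and the facial selectivity at C7 could be lower than the allylic-strain model predicts. The fallback uses known chemistry, the alkyllithium-induced [2,3]-Wittig contraction of a thirteen-membered bis-allylic ether that carries no carbonyl group. It sets out from 28: 1,2-reduction of the C1 ketone with i-Bu2AlH (CH2Cl2, −78 °C) would give the C1 carbinol F1, and TBSCl/imidazole its silyl ether F2. n-BuLi (THF, −78 to −20 °C) would then generate the unstabilised C6 carbanion, favoured over C13 because it is a pentadienyl-type anion, and its [2,3]-shift would give the ring-contracted C6 carbinol F3. Esterification with 41 as in step 23 would give the ester F4 and Bu4NF buffered with AcOH the triol F5. MnO2 (CH2Cl2, rt) would oxidise the C1 carbinol back to the furanone and the C8/C12 diol to the lactone, so the fallback comes back to the route at 47.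

2. Step 15. Intermolecular coupling (oligomerisation) may outrun ring closure, or the iodine may be lost reductively before the alkynylchromium adds; the α-hydroxy aldehyde could also rearrange as an α-ketol. The fallback changes the bond-forming reaction to a zinc acetylide addition. It sets out from 20: K2CO3/MeOH would remove the alkynyl silyl group to give the terminal alkyne F6, CeCl3·7H2O/oxalic acid as in step 13 the diol F7, and Parikh–Doering oxidation as in step 14 the aldehyde F8. Slow addition of F8 to Zn(OTf)2 and Et3N in toluene at 60 °C should close the ring, and the fallback comes back to the route at 25.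

3. Step 10. Transfer of the hydroxymethyl group from tin may be slow at the hindered alkenyl iodide, so that protodeiodination or butyl transfer competes. The fallback introduces C12 by carbonylation instead. It sets out from 17: Pd(PPh3)2Cl2, CO (1 atm) and Et3N in THF would give the butenolide F9 by carbonylative lactonisation onto O8. i-Bu2AlH (CH2Cl2, −78 to 0 °C) would reduce the lactone to the diol, and the fallback comes back to the route at 19.

Further compounds
F1 | step 18 | C1 carbinol of 28 (3-hydroxy-2,3-dihydrofuran, C1 epimers) | CC(C)(C)[Si](C)(C)OC/C1=C\[C@@H](O[Si](C)(C)C(C)(C)C)C[C@@]2(C)OC(=CC2O)/C(C)=C\COC1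
F2 | step 18 | O1 TBS ether of F1 | CC(C)(C)[Si](C)(C)OC/C1=C\[C@@H](O[Si](C)(C)C(C)(C)C)C[C@@]2(C)OC(=CC2O[Si](C)(C)C(C)(C)C)/C(C)=C\COC1
F3 | step 18 | ring-contracted C6 carbinol with O1, O8 and O12 as TBS ethers | C=C(CO[Si](C)(C)C(C)(C)C)[C@@H]1[C@@H](O[Si](C)(C)C(C)(C)C)C[C@@]2(C)OC(=CC2O[Si](C)(C)C(C)(C)C)/C(C)=C\[C@H]1O
F4 | step 18 | O6 ester of F3 with acid 41 | C=C(CO[Si](C)(C)C(C)(C)C)[C@@H]1[C@@H](O[Si](C)(C)C(C)(C)C)C[C@@]2(C)OC(=CC2O[Si](C)(C)C(C)(C)C)/C(C)=C\[C@H]1OC(=O)/C(=C/C)COCc1ccc(OC)cc1
F5 | step 18 | C1,C8,C12 triol of F4 | C=C(CO)[C@@H]1[C@@H](O)C[C@@]2(C)OC(=CC2O)/C(C)=C\[C@H]1OC(=O)/C(=C/C)COCc1ccc(OC)cc1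
F6 | step 15 | terminal alkyne from 20 (C2–H) | C#C/C(C)=C\COC/C(CO[Si](C)(C)C(C)(C)C)=C/[C@@H](O[Si](C)(C)C(C)(C)C)C[C@]1(C)COC(C)(C)O1
F7 | step 15 | C1,C10 diol of F6 | C#C/C(C)=C\COC/C(CO[Si](C)(C)C(C)(C)C)=C/[C@@H](O[Si](C)(C)C(C)(C)C)C[C@@](C)(O)CO
F8 | step 15 | C1 aldehyde of F7 | C#C/C(C)=C\COC/C(CO[Si](C)(C)C(C)(C)C)=C/[C@@H](O[Si](C)(C)C(C)(C)C)C[C@@](C)(O)C=O
F9 | step 10 | butenolide (O8–C12 lactone, C7=C11 in the ring, C13 ether on C11) | O=C1O[C@@H](C[C@]2(C)COC(C)(C)O2)C=C1COC/C=C(C)\C#C[Si](C)(C)C
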